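**Strategy**

Everything rests on making the crowded central ether (B6–O–C1, rings B and C) inside a ring and then deleting the tether. Two features of the target allow this: C1 stands opposite the C4 oxygen on ring C, and B5, the neighbour of B6 on ring B, carries only hydrogen. A carbonyl tying B5 to C1 gives benzophenone 19, with C4–OH and B6–OH as its only free phenols. Its anodic oxidation should join the B6 oxygen to C1, closing a spiro benzofuranone and turning ring C into a cyclohexadienone (20). Methoxide later severs the carbonyl–C1 bond, ring C rearomatises, and the leftover B5 carboxyl is shed before global demethylation.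

Key step: step 11

**Remarks before the route**

- Labels: ring A is the terminal 3,5-dioxygenated phenoxy ring. Ring B is the central ring: B1 carries O–ring A, B2 and B4 carry oxygen, B3 and B5 are CH, and B6 carries the oxygen bound to ring C. Ring C is the hexasubstituted ring: C1 is the ether carbon, C2 and C6 carry oxygen, C3 and C5 carry the 2,4,6-trioxygenated phenyl rings D and E, and C4 carries OH.
- Structure check: 19 and 20 place every target atom correctly, so no constitutional change is made. The target has no stereocentre and no stereogenic axis, because every biaryl axis carries a symmetric ring.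
- Design notes: the bridge ketone is made by adding a B5 aryllithium to the ring C aldehyde. An acyl migration or Friedel–Crafts acylation on ring B would have to choose between B5 and the equally activated B3 (para to the B6 oxygen). The bromine that marks B5 is installed before ring A is attached, where symmetry makes its position unambiguous. All spectator oxygens are methyl ethers, so methoxide exchange at the methoxy-bearing dienone carbons of 20 is degenerate. Both free phenols of 19 are released together from MOM ethers.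
- Assumption: the C4 hydroxyl of 19 (para to the ketone, not hydrogen-bonded) is taken as the more acidic and more easily oxidised phenol. A cyclic voltammogram of 19 with and without 2,6-lutidine would be recorded first to set the working potential.

**Route**

Step 1
Reactants: 1 4-hydroxy-2,6-dimethoxybenzaldehyde
Product: 2 3,5-dibromo-4-hydroxy-2,6-dimethoxybenzaldehyde
Conditions: NBS (2.05 equiv), MeCN, 0 °C to rt
Reagents that add atoms: N-bromosuccinimide, O=C1CCC(=O)N1Br
Why: Electrophilic aromatic bromination; the only two ring CH positions are ortho to the phenol and flanked by methoxy groups, so dibromination is regiochemically unambiguous, and a near-stoichiometric charge at low temperature limits ipso attack at the formyl carbon.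

Step 2
Reactants: 2 3,5-dibromo-4-hydroxy-2,6-dimethoxybenzaldehyde
Product: 3 3,5-dibromo-2,6-dimethoxy-4-(methoxymethoxy)benzaldehyde
Conditions: NaH, THF–DMF, 0 °C; MOMCl, 0 °C to rt
Reagents that add atoms: chloromethyl methyl ether, COCCl
Why: Williamson-type O-alkylation of the acidic phenoxide with a reactive α-chloro ether; the slim acetal will fit between two ortho aryl groups and is removable in mild acid.

Step 3
Reactants: 3 3,5-dibromo-2,6-dimethoxy-4-(methoxymethoxy)benzaldehyde; 4 1,3,5-trimethoxybenzene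
Product: 8 2,6-dimethoxy-4-(methoxymethoxy)-3,5-bis(2,4,6-trimethoxyphenyl)benzaldehyde, via 2,4,6-trimethoxyphenyllithium 5 (not isolated), via (2,4,6-trimethoxyphenyl)zinc chloride 6 (not isolated), via monoarylated bromoaldehyde 7 (not isolated)
Conditions: 4 (2.6 equiv), n-BuLi (2.5 equiv), THF, 0 °C to rt; ZnCl2 (2.7 equiv), THF, rt; then 3, Pd(OAc)2 (5 mol %), 2-dicyclohexylphosphino-2',6'-diisopropoxybiphenyl (10 mol %), THF–NMP, 70 °C
Reagents that add atoms: none
Why: Lithiation of 4 between two methoxy groups, transmetalation to zinc and twofold Negishi coupling; palladium with a bulky dialkylbiarylphosphine is known to form tetra-ortho-substituted biaryls from arylzinc halides, the ortho groups here are only alkoxy, and arylzinc reagents do not add to the aldehyde.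

Step 4
Reactants: 9 3,5-dimethoxybenzaldehyde
Product: 10 2,6-dibromo-3,5-dimethoxybenzaldehyde
Conditions: Br2 (2.2 equiv), AcOH, rt
Reagents that add atoms: bromine, BrBr
Why: Electrophilic aromatic bromination; each position ortho to the formyl group is para to one methoxy and ortho to the other and should react before the crowded position between the two methoxy groups, as in the usual 2,6-dihalogenation of 3,5-dimethoxyaryl carbonyl compounds.

Step 5
Reactants: 10 2,6-dibromo-3,5-dimethoxybenzaldehyde; 11 3,5-dimethoxyphenol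
Product: 12 2-bromo-6-(3,5-dimethoxyphenoxy)-3,5-dimethoxybenzaldehyde
Conditions: 10 (1.5 equiv), 11 (1.0 equiv), CuI (10 mol %), picolinic acid (20 mol %), K3PO4, DMSO, 90 °C
Reagents that add atoms: none
Why: Ullmann-type copper-catalysed diaryl ether synthesis; the two C–Br bonds are equivalent and activated by the ortho formyl group, so either gives the same product, and using the phenol as limiting partner against excess dibromide should hold the reaction at monosubstitution.

Step 6
Reactants: 12 2-bromo-6-(3,5-dimethoxyphenoxy)-3,5-dimethoxybenzaldehyde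
Product: 14 2-bromo-6-(3,5-dimethoxyphenoxy)-3,5-dimethoxyphenol, via aryl formate 13 (not isolated)
Conditions: mCPBA, CH2Cl2, 0 °C to rt; then K2CO3, MeOH, rt
Reagents that add atoms: meta-chloroperoxybenzoic acid, O=C(OO)c1cccc(Cl)c1
Why: Baeyer–Villiger (Dakin-type) oxidation; in the Criegee adduct of an ortho-aryloxy, doubly ortho-substituted benzaldehyde the aryl group migrates in preference to hydride, and the formate is removed by transesterification.

Step 7
Reactants: 14 2-bromo-6-(3,5-dimethoxyphenoxy)-3,5-dimethoxyphenol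
Product: 15 1-bromo-3-(3,5-dimethoxyphenoxy)-4,6-dimethoxy-2-(methoxymethoxy)benzene
Conditions: NaH, THF–DMF, 0 °C; MOMCl, 0 °C to rt
Reagents that add atoms: chloromethyl methyl ether, COCCl
Why: Williamson-type O-alkylation; the acetal masks the phenol during halogen–metal exchange and should stabilise the neighbouring carbanion by chelating lithium.

Step 8
Reactants: 15 1-bromo-3-(3,5-dimethoxyphenoxy)-4,6-dimethoxy-2-(methoxymethoxy)benzene; 8 2,6-dimethoxy-4-(methoxymethoxy)-3,5-bis(2,4,6-trimethoxyphenyl)benzaldehyde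
Product: 17 rac-[3-(3,5-dimethoxyphenoxy)-4,6-dimethoxy-2-(methoxymethoxy)phenyl][2,6-dimethoxy-4-(methoxymethoxy)-3,5-bis(2,4,6-trimethoxyphenyl)phenyl]methanol, via B5 aryllithium 16 (not isolated)
Conditions: 15 (1.3 equiv), n-BuLi, THF, −78 °C; then 8, −78 to 0 °C; then H2O
Reagents that add atoms: none
Why: Bromine–lithium exchange followed by 1,2-addition of the aryllithium to a non-enolisable aldehyde; exchange at −78 °C is far faster than deprotonation of the other alkoxy-flanked ring positions, so the carbanion sits at B5 only, and the carbinol centre forms as a racemate that the next step erases.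

Step 9
Reactants: 17 rac-[3-(3,5-dimethoxyphenoxy)-4,6-dimethoxy-2-(methoxymethoxy)phenyl][2,6-dimethoxy-4-(methoxymethoxy)-3,5-bis(2,4,6-trimethoxyphenyl)phenyl]methanol
Product: 18 [3-(3,5-dimethoxyphenoxy)-4,6-dimethoxy-2-(methoxymethoxy)phenyl][2,6-dimethoxy-4-(methoxymethoxy)-3,5-bis(2,4,6-trimethoxyphenyl)phenyl]methanone
Conditions: Dess–Martin periodinane, NaHCO3, CH2Cl2, rt
Reagents that add atoms: none
Why: Dess–Martin oxidation of a hindered diarylmethanol to the benzophenone; the buffered, non-acidic medium avoids ionisation of the electron-rich benzhydrol and leaves both MOM acetals intact.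

Step 10
Reactants: 18 [3-(3,5-dimethoxyphenoxy)-4,6-dimethoxy-2-(methoxymethoxy)phenyl][2,6-dimethoxy-4-(methoxymethoxy)-3,5-bis(2,4,6-trimethoxyphenyl)phenyl]methanone
Product: 19 [3-(3,5-dimethoxyphenoxy)-2-hydroxy-4,6-dimethoxyphenyl][4-hydroxy-2,6-dimethoxy-3,5-bis(2,4,6-trimethoxyphenyl)phenyl]methanone
Conditions: 1.25 M HCl in MeOH, THF, 40 °C
Reagents that add atoms: none
Why: Acid-catalysed acetal exchange with methanol removes both MOM groups in one operation, while aryl methyl ethers, the diaryl ether and the diaryl ketone are inert under these mild conditions.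

Step 11
Reactants: 19 [3-(3,5-dimethoxyphenoxy)-2-hydroxy-4,6-dimethoxyphenyl][4-hydroxy-2,6-dimethoxy-3,5-bis(2,4,6-trimethoxyphenyl)phenyl]methanone
Product: 20 7-(3,5-dimethoxyphenoxy)-2',4,6,6'-tetramethoxy-3',5'-bis(2,4,6-trimethoxyphenyl)-3H-spiro[1-benzofuran-2,1'-cyclohexa[2,5]diene]-3,4'-dione
Conditions: undivided cell, graphite anode, Pt cathode, Bu4NBF4 (0.1 M), 2,6-lutidine (3 equiv), MeCN–HFIP (9:1), 5 mM in 19, anode held near +0.9 V vs Ag/AgCl (first phenol wave), 2.1 F/mol, 0 °C
Reagents that add atoms: none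
Why: Base-assisted removal of two electrons from the C4 hydroxyl of ring C gives a phenoxenium-type species (or a phenoxyl radical that is oxidised again after attack) with electrophilic character at the para carbon C1, and the B6 oxygen, held beside C1 by the B5–CO–C1 bridge, adds there with loss of the second proton while lutidinium is reduced to hydrogen at platinum. The closest known reaction type is the oxidative cyclisation of 2,4'-dihydroxybenzophenones to grisadienones, which is established with chemical oxidants and at an anode. The single new ring, the furanone (O, B6, B5, carbonyl carbon, C1), closes in a 5-exo-trig mode through the new O–C1 bond. No stereocentre arises, because the two arms of the cyclohexadienone at the spiro carbon are identical. The step needs chemoselective oxidation of the C4 phenol beside five polyalkoxy rings and the B6 phenol: the lutidine-assisted phenol wave should lie well below the potentials of the aryl ethers, and the B6 hydroxyl is hydrogen-bonded to the ketone and harder to oxidise, which also disfavours its closure onto ring A. Oxygen rather than carbon attack, and C1 rather than C3 or C5, follow from geometry, since only the B6 oxygen reaches ring C and only C1 gives an unstrained ring, while high dilution and charge control should suppress intermolecular coupling through B3 and over-oxidation of 20.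

Step 12
Reactants: 20 7-(3,5-dimethoxyphenoxy)-2',4,6,6'-tetramethoxy-3',5'-bis(2,4,6-trimethoxyphenyl)-3H-spiro[1-benzofuran-2,1'-cyclohexa[2,5]diene]-3,4'-dione
Product: 21 methyl 3-(3,5-dimethoxyphenoxy)-2-[4-hydroxy-2,6-dimethoxy-3,5-bis(2,4,6-trimethoxyphenyl)phenoxy]-4,6-dimethoxybenzoate
Conditions: NaOMe (3 equiv), MeOH–THF, 0 °C to rt; then dilute HCl
Reagents that add atoms: sodium methoxide, C[O-].[Na+]
Why: Retro-Claisen-type cleavage; methoxide adds to the benzofuranone carbonyl and the adduct expels C1, because the departing carbanion is the para carbon of a cyclohexadienone and becomes an aromatic phenoxide, while methoxide substitution at the methoxy-bearing dienone carbons is degenerate.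

Step 13
Reactants: 21 methyl 3-(3,5-dimethoxyphenoxy)-2-[4-hydroxy-2,6-dimethoxy-3,5-bis(2,4,6-trimethoxyphenyl)phenoxy]-4,6-dimethoxybenzoate
Product: 23 4-[2-(3,5-dimethoxyphenoxy)-3,5-dimethoxyphenoxy]-3,5-dimethoxy-2,6-bis(2,4,6-trimethoxyphenyl)phenol, via benzoic acid 22 (not isolated)
Conditions: KOH, 1,4-dioxane–H2O, 100 °C, argon; then 6 M HCl to pH 1, 80 °C
Reagents that add atoms: none
Why: Ester saponification followed by acid-promoted protodecarboxylation; the carboxyl at B5 has oxygen substituents at both ortho positions and the para position, so ipso protonation and loss of CO2 should be as easy as for 2,4,6-trialkoxybenzoic acids.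

Step 14
Reactants: 23 4-[2-(3,5-dimethoxyphenoxy)-3,5-dimethoxyphenoxy]-3,5-dimethoxy-2,6-bis(2,4,6-trimethoxyphenyl)phenol
Product: 24 4-[2-(3,5-dihydroxyphenoxy)-3,5-dihydroxyphenoxy]-2,6-bis(2,4,6-trihydroxyphenyl)benzene-1,3,5-triol (CNP0228669.0)
Conditions: BBr3 (30 equiv), CH2Cl2, −78 °C to rt, argon; then MeOH, H2O, 0 °C
Reagents that add atoms: none
Why: BBr3 demethylation cleaves all twelve aryl methyl ethers while diaryl ether and biaryl bonds are stable, and keeping the mixture at or below room temperature should avoid acid-driven cyclodehydration of the ortho,ortho'-dihydroxybiaryl units to dibenzofurans.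

**Compound list**

1 | 4-hydroxy-2,6-dimethoxybenzaldehyde | COc1cc(O)cc(OC)c1C=O | starting material
2 | 3,5-dibromo-4-hydroxy-2,6-dimethoxybenzaldehyde | O=Cc1c(OC)c(Br)c(O)c(Br)c1OC | intermediate
3 | 3,5-dibromo-2,6-dimethoxy-4-(methoxymethoxy)benzaldehyde | O=Cc1c(OC)c(Br)c(OCOC)c(Br)c1OC | intermediate
4 | 1,3,5-trimethoxybenzene | COc1cc(OC)cc(OC)c1 | starting material
5 | 2,4,6-trimethoxyphenyllithium | [Li]c1c(OC)cc(OC)cc1OC | intermediate
6 | (2,4,6-trimethoxyphenyl)zinc chloride | Cl[Zn]c1c(OC)cc(OC)cc1OC | intermediate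
7 | 3-bromo-2,6-dimethoxy-4-(methoxymethoxy)-5-(2,4,6-trimethoxyphenyl)benzaldehyde | O=Cc1c(OC)c(Br)c(OCOC)c(-c2c(OC)cc(OC)cc2OC)c1OC | intermediate
8 | 2,6-dimethoxy-4-(methoxymethoxy)-3,5-bis(2,4,6-trimethoxyphenyl)benzaldehyde | O=Cc1c(OC)c(-c2c(OC)cc(OC)cc2OC)c(OCOC)c(-c2c(OC)cc(OC)cc2OC)c1OC | intermediate
9 | 3,5-dimethoxybenzaldehyde | COc1cc(C=O)cc(OC)c1 | starting material
10 | 2,6-dibromo-3,5-dimethoxybenzaldehyde | O=Cc1c(Br)c(OC)cc(OC)c1Br | intermediate
11 | 3,5-dimethoxyphenol | COc1cc(O)cc(OC)c1 | starting material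
12 | 2-bromo-6-(3,5-dimethoxyphenoxy)-3,5-dimethoxybenzaldehyde | O=Cc1c(Br)c(OC)cc(OC)c1Oc1cc(OC)cc(OC)c1 | intermediate
13 | 2-bromo-6-(3,5-dimethoxyphenoxy)-3,5-dimethoxyphenyl formate | O=COc1c(Br)c(OC)cc(OC)c1Oc1cc(OC)cc(OC)c1 | intermediate
14 | 2-bromo-6-(3,5-dimethoxyphenoxy)-3,5-dimethoxyphenol | Oc1c(Br)c(OC)cc(OC)c1Oc1cc(OC)cc(OC)c1 | intermediate
15 | 1-bromo-3-(3,5-dimethoxyphenoxy)-4,6-dimethoxy-2-(methoxymethoxy)benzene | COCOc1c(Br)c(OC)cc(OC)c1Oc1cc(OC)cc(OC)c1 | intermediate
16 | [3-(3,5-dimethoxyphenoxy)-4,6-dimethoxy-2-(methoxymethoxy)phenyl]lithium | [Li]c1c(OC)cc(OC)c(Oc2cc(OC)cc(OC)c2)c1OCOC | intermediate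
17 | rac-[3-(3,5-dimethoxyphenoxy)-4,6-dimethoxy-2-(methoxymethoxy)phenyl][2,6-dimethoxy-4-(methoxymethoxy)-3,5-bis(2,4,6-trimethoxyphenyl)phenyl]methanol | COc1cc(OC)cc(Oc2c(OC)cc(OC)c(C(O)c3c(OC)c(-c4c(OC)cc(OC)cc4OC)c(OCOC)c(-c4c(OC)cc(OC)cc4OC)c3OC)c2OCOC)c1 | intermediate
18 | [3-(3,5-dimethoxyphenoxy)-4,6-dimethoxy-2-(methoxymethoxy)phenyl][2,6-dimethoxy-4-(methoxymethoxy)-3,5-bis(2,4,6-trimethoxyphenyl)phenyl]methanone | COc1cc(OC)cc(Oc2c(OC)cc(OC)c(C(=O)c3c(OC)c(-c4c(OC)cc(OC)cc4OC)c(OCOC)c(-c4c(OC)cc(OC)cc4OC)c3OC)c2OCOC)c1 | intermediate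
19 | [3-(3,5-dimethoxyphenoxy)-2-hydroxy-4,6-dimethoxyphenyl][4-hydroxy-2,6-dimethoxy-3,5-bis(2,4,6-trimethoxyphenyl)phenyl]methanone | COc1cc(OC)cc(Oc2c(OC)cc(OC)c(C(=O)c3c(OC)c(-c4c(OC)cc(OC)cc4OC)c(O)c(-c4c(OC)cc(OC)cc4OC)c3OC)c2O)c1 | intermediate
20 | 7-(3,5-dimethoxyphenoxy)-2',4,6,6'-tetramethoxy-3',5'-bis(2,4,6-trimethoxyphenyl)-3H-spiro[1-benzofuran-2,1'-cyclohexa[2,5]diene]-3,4'-dione | COc1cc(OC)cc(Oc2c(OC)cc(OC)c3c2OC2(C3=O)C(OC)=C(c3c(OC)cc(OC)cc3OC)C(=O)C(c3c(OC)cc(OC)cc3OC)=C2OC)c1 | intermediate
21 | methyl 3-(3,5-dimethoxyphenoxy)-2-[4-hydroxy-2,6-dimethoxy-3,5-bis(2,4,6-trimethoxyphenyl)phenoxy]-4,6-dimethoxybenzoate | COC(=O)c1c(OC)cc(OC)c(Oc2cc(OC)cc(OC)c2)c1Oc1c(OC)c(-c2c(OC)cc(OC)cc2OC)c(O)c(-c2c(OC)cc(OC)cc2OC)c1OC | intermediate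
22 | 3-(3,5-dimethoxyphenoxy)-2-[4-hydroxy-2,6-dimethoxy-3,5-bis(2,4,6-trimethoxyphenyl)phenoxy]-4,6-dimethoxybenzoic acid | OC(=O)c1c(OC)cc(OC)c(Oc2cc(OC)cc(OC)c2)c1Oc1c(OC)c(-c2c(OC)cc(OC)cc2OC)c(O)c(-c2c(OC)cc(OC)cc2OC)c1OC | intermediate
23 | 4-[2-(3,5-dimethoxyphenoxy)-3,5-dimethoxyphenoxy]-3,5-dimethoxy-2,6-bis(2,4,6-trimethoxyphenyl)phenol | COc1cc(OC)cc(Oc2c(OC)cc(OC)cc2Oc2c(OC)c(-c3c(OC)cc(OC)cc3OC)c(O)c(-c3c(OC)cc(OC)cc3OC)c2OC)c1 | intermediate
24 | 4-[2-(3,5-dihydroxyphenoxy)-3,5-dihydroxyphenoxy]-2,6-bis(2,4,6-trihydroxyphenyl)benzene-1,3,5-triol | Oc1cc(O)cc(Oc2c(O)cc(O)cc2Oc2c(O)c(-c3c(O)cc(O)cc3O)c(O)c(-c3c(O)cc(O)cc3O)c2O)c1 | target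

**Step count and risks**

Total steps: 14. Longest linear sequence: 11 steps (steps 4 to 14, from 3,5-dimethoxybenzaldehyde 9); the ring C branch (steps 1 to 3) joins at step 8.

Steps most likely to fail:

Step 11 (key step). Electron removal may begin at the ring B phenol or at a polyalkoxy ring instead of the C4 phenol. That would lead to closure of the B6 oxygen onto ring A, intermolecular coupling through B3, or over-oxidation of the dienone. The fallback drops oxidation and the tether and makes the same ether by cross-coupling. It sets out from 14 and 8 and returns at 23. Bromophenol 14 would be hydrodebrominated (H2, Pd/C, Et3N, EtOAc) to 2-(3,5-dimethoxyphenoxy)-3,5-dimethoxyphenol F1 and converted with Tf2O and pyridine into 2-(3,5-dimethoxyphenoxy)-3,5-dimethoxyphenyl trifluoromethanesulfonate F2. Aldehyde 8 would undergo Baeyer–Villiger oxidation (mCPBA) to 2,6-dimethoxy-4-(methoxymethoxy)-3,5-bis(2,4,6-trimethoxyphenyl)phenyl formate F3, and methanolysis (K2CO3, MeOH) would give 2,6-dimethoxy-4-(methoxymethoxy)-3,5-bis(2,4,6-trimethoxyphenyl)phenol F4. Buchwald–Hartwig etherification of F2 with F4 (Pd(OAc)2, 2-di-tert-butylphosphino-2',4',6'-triisopropylbiphenyl, K3PO4, toluene, 100 °C, slow addition of the triflate) would give 1-[2-(3,5-dimethoxyphenoxy)-3,5-dimethoxyphenoxy]-2,6-dimethoxy-4-(methoxymethoxy)-3,5-bis(2,4,6-trimethoxyphenyl)benzene F5. HCl in MeOH would then remove the MOM group and deliver 23, which continues with step 14.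

Step 3. After the first coupling, oxidative addition and transmetalation at the remaining, now heavily flanked C–Br bond may stall, so that hydrodebromination of 7 competes. The fallback replaces palladium cross-coupling with ligand-coupling arylation of the free phenol. It sets out from 1 and 4 and returns at 8. Arene 4 would be plumbated with Pb(OAc)4 (AcOH–CHCl3, rt) to (2,4,6-trimethoxyphenyl)lead triacetate F6, an aryl derivative of tetravalent lead. Phenol 1 would be arylated at both ortho positions with F6 in CHCl3–pyridine at 60 °C (Pinhey arylation) to give 4-hydroxy-2,6-dimethoxy-3,5-bis(2,4,6-trimethoxyphenyl)benzaldehyde F7. MOM protection under the conditions of step 2 would give 8.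

Step 5. Control over the degree of substitution may be lost (second etherification of 12), or coupling at the doubly ortho-substituted bromide may be slow enough for copper-mediated hydrodebromination to compete. The fallback uses a substrate with a single C–Br bond and places the B5 carbanion by directed metalation instead of bromine–lithium exchange. It sets out from 9 and 11 and returns at 16, and so at 17. Monobromination of 9 (NBS, 1.05 equiv, MeCN) would give 2-bromo-3,5-dimethoxybenzaldehyde F8. Ullmann etherification with 11 under the conditions of step 5, now driven to completion, would give 2-(3,5-dimethoxyphenoxy)-3,5-dimethoxybenzaldehyde F9. Baeyer–Villiger oxidation would pass through 2-(3,5-dimethoxyphenoxy)-3,5-dimethoxyphenyl formate F10 to the phenol F1 already described for step 11. MOM protection would give 2-(3,5-dimethoxyphenoxy)-1,5-dimethoxy-3-(methoxymethoxy)benzene F11. Directed ortho-lithiation of F11 (n-BuLi, THF, 0 °C) between the OMOM and OMe groups would generate aryllithium 16, which adds to 8 as in step 8. The site of metalation would have to be confirmed by a deuterium quench before use, since B3 and the ring A position between two methoxy groups are also acidic.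

Further compounds
F1 | step 11 | 2-(3,5-dimethoxyphenoxy)-3,5-dimethoxyphenol | COc1cc(OC)cc(Oc2c(OC)cc(OC)cc2O)c1
F2 | step 11 | 2-(3,5-dimethoxyphenoxy)-3,5-dimethoxyphenyl trifluoromethanesulfonate | COc1cc(OC)cc(Oc2c(OC)cc(OC)cc2OS(=O)(=O)C(F)(F)F)c1
F3 | step 11 | 2,6-dimethoxy-4-(methoxymethoxy)-3,5-bis(2,4,6-trimethoxyphenyl)phenyl formate | O=COc1c(OC)c(-c2c(OC)cc(OC)cc2OC)c(OCOC)c(-c2c(OC)cc(OC)cc2OC)c1OC
F4 | step 11 | 2,6-dimethoxy-4-(methoxymethoxy)-3,5-bis(2,4,6-trimethoxyphenyl)phenol | Oc1c(OC)c(-c2c(OC)cc(OC)cc2OC)c(OCOC)c(-c2c(OC)cc(OC)cc2OC)c1OC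
F5 | step 11 | 1-[2-(3,5-dimethoxyphenoxy)-3,5-dimethoxyphenoxy]-2,6-dimethoxy-4-(methoxymethoxy)-3,5-bis(2,4,6-trimethoxyphenyl)benzene | COc1cc(OC)cc(Oc2c(OC)cc(OC)cc2Oc2c(OC)c(-c3c(OC)cc(OC)cc3OC)c(OCOC)c(-c3c(OC)cc(OC)cc3OC)c2OC)c1
F6 | step 3 | (2,4,6-trimethoxyphenyl)lead triacetate | COc1cc(OC)c([Pb](OC(C)=O)(OC(C)=O)OC(C)=O)c(OC)c1
F7 | step 3 | 4-hydroxy-2,6-dimethoxy-3,5-bis(2,4,6-trimethoxyphenyl)benzaldehyde | O=Cc1c(OC)c(-c2c(OC)cc(OC)cc2OC)c(O)c(-c2c(OC)cc(OC)cc2OC)c1OC
F8 | step 5 | 2-bromo-3,5-dimethoxybenzaldehyde | O=Cc1cc(OC)cc(OC)c1Br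
F9 | step 5 | 2-(3,5-dimethoxyphenoxy)-3,5-dimethoxybenzaldehyde | O=Cc1cc(OC)cc(OC)c1Oc1cc(OC)cc(OC)c1
F10 | step 5 | 2-(3,5-dimethoxyphenoxy)-3,5-dimethoxyphenyl formate | O=COc1cc(OC)cc(OC)c1Oc1cc(OC)cc(OC)c1
F11 | step 5 | 2-(3,5-dimethoxyphenoxy)-1,5-dimethoxy-3-(methoxymethoxy)benzene | COCOc1cc(OC)cc(OC)c1Oc1cc(OC)cc(OC)c1
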